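**Retrosynthetic overview**
- The strategy rests on the enol-lactone bond O1–C5 and the exocyclic C5=C6(H)Br of the furanone ring (the only ring), with Br anti to O1 and syn to C4. Both arise from one anti addition of a carboxylate oxygen and electrophilic bromine across a terminal alkyne C5≡C6, so the last step is a 5-exo-dig bromolactonisation of (R,E)-2-(1-acetoxybutyl)-3-bromopent-2-en-4-ynoic acid.
- The carboxyl carbon C2 comes from CO by carbonylation of a C3–I bond. The trans C3–I/C4–Br pair comes from anti addition of IBr to the inner alkyne of a silyl-capped 1,3-diyne.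
- The diyne comes from Cadiot–Chodkiewicz coupling of (R)-hex-1-yn-3-ol with (bromoethynyl)triisopropylsilane. Lipase resolution of the alkynol sets the only stereocentre.
- Ring order: the single furanone ring is closed last; no step follows it.

Key step: step 8

Remark: atoms are numbered as in the lactone (O1, C2 carbonyl, C3, C4, C5, exocyclic C6, side-chain carbinol C1') also in the open-chain precursors. Commercial hex-1-yn-3-ol is taken to be racemic. The target is the (R)-acetate with the (E) exocyclic alkene.

**Step 1**
Reactants: 1 racemic hex-1-yn-3-ol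
Product: 2 (R)-hex-1-yn-3-ol (the unreacted enantiomer)
Conditions: Novozym 435 (immobilised Candida antarctica lipase B), vinyl acetate, hexane, 30 °C, taken to about 55–60% conversion; alcohol separated from the acetate by chromatography
Reagents that add atoms: none
Why: Lipase-catalysed kinetic resolution by enantioselective transesterification: with ethynyl as the small and propyl as the large substituent the enzyme should acylate the (S)-alcohol faster, so running past half conversion should leave the (R)-alcohol, whose carbinol carbon becomes C1' of the target, in high enantiomeric purity.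

**Step 2**
Reactants: 3 ethynyltriisopropylsilane
Product: 4 (bromoethynyl)triisopropylsilane
Conditions: NBS, AgNO3 (10 mol%), acetone, rt
Reagents that add atoms: N-bromosuccinimide, O=C1CCC(=O)N1Br
Why: Silver-catalysed electrophilic bromination of a terminal alkyne through the silver acetylide gives the 1-bromoalkyne needed as the electrophilic coupling partner.

**Step 3**
Reactants: 2 (R)-hex-1-yn-3-ol; 4 (bromoethynyl)triisopropylsilane
Product: 5 (R)-8-(triisopropylsilyl)octa-5,7-diyn-4-ol
Conditions: CuCl (5 mol%), NH2OH·HCl, 30% aq. n-BuNH2, Et2O, 0 °C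
Reagents that add atoms: none
Why: Cadiot–Chodkiewicz coupling: the copper acetylide of 2 couples with bromoalkyne 4 to the unsymmetrical 1,3-diyne, hydroxylamine keeps copper monovalent to suppress homocoupling, and the carbinol centre is not involved.

**Step 4**
Reactants: 5 (R)-8-(triisopropylsilyl)octa-5,7-diyn-4-ol
Product: 6 (R)-8-(triisopropylsilyl)octa-5,7-diyn-4-yl acetate
Conditions: Ac2O, pyridine, DMAP (cat.), CH2Cl2, 0 °C to rt
Reagents that add atoms: acetic anhydride, CC(=O)OC(C)=O
Why: DMAP-catalysed O-acylation of the secondary alcohol occurs at oxygen with retention of the (R) configuration; it follows the coupling because aqueous butylamine would aminolyse the ester.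

**Step 5**
Reactants: 6 (R)-8-(triisopropylsilyl)octa-5,7-diyn-4-yl acetate
Product: 7 (R,E)-6-bromo-5-iodo-8-(triisopropylsilyl)oct-5-en-7-yn-4-yl acetate
Conditions: IBr (1.05 equiv), CH2Cl2, −78 to −20 °C, dark
Reagents that add atoms: iodine monobromide, BrI
Why: Electrophilic anti iodobromination of an alkyne: iodine should engage the inner alkyne C3≡C4, away from the bulky silyl group, and bromide should open the iodine-bridged ion anti at C4, the carbon remote from the electron-withdrawing acetoxy group and conjugated to the second alkyne, which places I on C3 trans to Br while the triisopropylsilyl group blocks attack at C6 and on the outer alkyne.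

**Step 6**
Reactants: 7 (R,E)-6-bromo-5-iodo-8-(triisopropylsilyl)oct-5-en-7-yn-4-yl acetate; 8 carbon monoxide
Product: 9 (R,E)-2-(1-acetoxybutyl)-3-bromo-5-(triisopropylsilyl)pent-2-en-4-ynoic acid
Conditions: Pd(PPh3)4 (10 mol%), CO (1 atm), iPr2NEt, THF/H2O, 45 °C; then aq. KHSO4
Reagents that add atoms: water, O
Why: Palladium-catalysed hydroxycarbonylation: zerovalent palladium should insert into the C3–I bond much faster than into C4–Br at this temperature, CO inserts and water cleaves the acylpalladium with retention of alkene geometry, so the carboxyl group ends cis to the alkynyl group, and the non-nucleophilic amine spares the acetate.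

**Step 7**
Reactants: 9 (R,E)-2-(1-acetoxybutyl)-3-bromo-5-(triisopropylsilyl)pent-2-en-4-ynoic acid
Product: 10 (R,E)-2-(1-acetoxybutyl)-3-bromopent-2-en-4-ynoic acid
Conditions: Bu4NF, AcOH, THF, 0 °C to rt; then aq. KHSO4
Reagents that add atoms: none
Why: Fluoride-induced protodesilylation of the alkynylsilane is eased by the acceptor-stabilised acetylide leaving group, and the acetic acid buffer protects the acetate and the bromoacrylate from basic fluoride.

**Step 8**
Reactants: 10 (R,E)-2-(1-acetoxybutyl)-3-bromopent-2-en-4-ynoic acid
Product: 11 acetoxyfimbrolide, (R)-1-[(5E)-4-bromo-5-(bromomethylidene)-2-oxo-2,5-dihydrofuran-3-yl]butyl acetate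
Conditions: NBS (1.1 equiv), KHCO3, Bu4NOH (cat.), CH2Cl2/H2O, 0 °C to rt, dark
Reagents that add atoms: N-bromosuccinimide, O=C1CCC(=O)N1Br
Why: Bicarbonate and the tetrabutylammonium cation carry the carboxylate of 10 into dichloromethane, NBS transfers electrophilic bromine to the terminal alkyne C5≡C6, and the carboxylate oxygen, held cis to the ethynyl group by the C3=C4 geometry, opens the bromine-bridged alkyne at the internal carbon C5 from the side opposite to bromine, forming O1–C5 and C6–Br in one anti addition. The closest known reaction type is the halolactonisation of alk-2-en-4-ynoic acids with carboxyl cis to the alkyne to 5-(halomethylidene)furan-2(5H)-ones, together with the NBS/bicarbonate bromolactonisation of alk-4-ynoic acids to (E)-bromo enol lactones. The furanone ring is closed in 5-exo-dig mode. No stereocentre is created: the exocyclic alkene geometry (Br anti to O1, syn to C4) follows from the anti course of the addition, and the (R) acetoxy centre is a spectator. The step needs closure at C5 and not 6-endo-dig closure at C6 (a 5-bromopyran-2-one), which the terminal alkyne should secure because positive charge can build up only on the substituted carbon C5; it also needs bromine to leave the C3=C4 alkene alone, which its bromine and carboxyl substituents make too electron-poor to react, and exclusion of light guards the alkene geometry.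

**Compound list**
1 | racemic hex-1-yn-3-ol | CCCC(O)C#C | starting material
2 | (R)-hex-1-yn-3-ol | CCC[C@@H](O)C#C | intermediate
3 | ethynyltriisopropylsilane | C#C[Si](C(C)C)(C(C)C)C(C)C | starting material
4 | (bromoethynyl)triisopropylsilane | BrC#C[Si](C(C)C)(C(C)C)C(C)C | intermediate
5 | (R)-8-(triisopropylsilyl)octa-5,7-diyn-4-ol | CCC[C@@H](O)C#CC#C[Si](C(C)C)(C(C)C)C(C)C | intermediate
6 | (R)-8-(triisopropylsilyl)octa-5,7-diyn-4-yl acetate | CCC[C@@H](OC(C)=O)C#CC#C[Si](C(C)C)(C(C)C)C(C)C | intermediate
7 | (R,E)-6-bromo-5-iodo-8-(triisopropylsilyl)oct-5-en-7-yn-4-yl acetate | CCC[C@@H](OC(C)=O)/C(I)=C(\Br)C#C[Si](C(C)C)(C(C)C)C(C)C | intermediate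
8 | carbon monoxide | [C-]#[O+] | starting material
9 | (R,E)-2-(1-acetoxybutyl)-3-bromo-5-(triisopropylsilyl)pent-2-en-4-ynoic acid | CCC[C@@H](OC(C)=O)/C(C(=O)O)=C(\Br)C#C[Si](C(C)C)(C(C)C)C(C)C | intermediate
10 | (R,E)-2-(1-acetoxybutyl)-3-bromopent-2-en-4-ynoic acid | CCC[C@@H](OC(C)=O)/C(C(=O)O)=C(\Br)C#C | intermediate
11 | acetoxyfimbrolide, (R)-1-[(5E)-4-bromo-5-(bromomethylidene)-2-oxo-2,5-dihydrofuran-3-yl]butyl acetate | CCC[C@@H](OC(C)=O)C1=C(Br)/C(=C\Br)OC1=O | target

**Step count**
Total: 8 steps. Longest linear sequence: 7 steps (1 → 2 → 5 → 6 → 7 → 9 → 10 → 11; the branch from 3 through 4 is equally long).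

**Steps most likely to fail**

Step 5 (iodobromination). The iodine-bridged ion may be captured by the acetate carbonyl (acyloxy shift) instead of by bromide, or bromide may open it at the wrong carbon, so that regiocontrol or the acetate is lost. The fallback sets out from 5 and changes the directing group. IBr (CH2Cl2, −78 °C) is added to the free diynol, where no acyloxy participation is possible and the hydroxyl group directs inductively, to give (R,E)-6-bromo-5-iodo-8-(triisopropylsilyl)oct-5-en-7-yn-4-ol F1. Acetylation of F1 (Ac2O, pyridine, DMAP) comes back to the route at 7.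

Step 8 (bromolactonisation). The acceptor-substituted alkyne may react too slowly with NBS, the ring may close 6-endo, or the anti course may be eroded by reversible bromine transfer or light. The fallback sets out from 10 and separates ring closure from bromination. Stoichiometric Hg(OCOCF3)2 in CH2Cl2 should effect anti oxymercuration in 5-exo-dig mode, with divalent mercury anti to O1, to give (R)-1-[(5E)-4-bromo-2-oxo-5-{[(trifluoroacetoxy)mercurio]methylidene}-2,5-dihydrofuran-3-yl]butyl acetate F2. Brine converts F2 into (R)-1-[(5E)-4-bromo-5-[(chloromercurio)methylidene]-2-oxo-2,5-dihydrofuran-3-yl]butyl acetate F3. Bromodemercuration of F3 with Br2 in pyridine at low temperature, which proceeds with retention at the alkenyl carbon, comes back to the route at 11.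

Step 6 (hydroxycarbonylation). Competing oxidative addition at the activated C4–Br bond, ionisation of the allylic acetate by zerovalent palladium (with loss of the stereocentre), acetate hydrolysis in the aqueous base, or palladium-mediated cyclisation of the free acid onto the alkyne may erode the step. The fallback sets out from 7 and masks the acid. Anhydrous alkoxycarbonylation (Pd(PPh3)4, CO, 2-(trimethylsilyl)ethanol, iPr2NEt, DMF, 45 °C) should give 2-(trimethylsilyl)ethyl (R,E)-2-(1-acetoxybutyl)-3-bromo-5-(triisopropylsilyl)pent-2-en-4-ynoate F4. Bu4NF buffered with AcOH in THF then cleaves both the silylethyl ester (by fragmentation) and the alkynylsilane in one operation and comes back to the route at 10.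

**Further compounds**
F1 | step 5 | (R,E)-6-bromo-5-iodo-8-(triisopropylsilyl)oct-5-en-7-yn-4-ol | CCC[C@@H](O)/C(I)=C(\Br)C#C[Si](C(C)C)(C(C)C)C(C)C
F2 | step 8 | (R)-1-[(5E)-4-bromo-2-oxo-5-{[(trifluoroacetoxy)mercurio]methylidene}-2,5-dihydrofuran-3-yl]butyl acetate | CCC[C@@H](OC(C)=O)C1=C(Br)/C(=C\[Hg]OC(=O)C(F)(F)F)OC1=O
F3 | step 8 | (R)-1-[(5E)-4-bromo-5-[(chloromercurio)methylidene]-2-oxo-2,5-dihydrofuran-3-yl]butyl acetate | CCC[C@@H](OC(C)=O)C1=C(Br)/C(=C\[Hg]Cl)OC1=O
F4 | step 6 | 2-(trimethylsilyl)ethyl (R,E)-2-(1-acetoxybutyl)-3-bromo-5-(triisopropylsilyl)pent-2-en-4-ynoate | CCC[C@@H](OC(C)=O)/C(C(=O)OCC[Si](C)(C)C)=C(\Br)C#C[Si](C(C)C)(C(C)C)C(C)C
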